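## Structural features

The target, 14 (C15H25Br2ClO), is a halogenated cuparane-type sesquiterpenoid made of two carbocycles that share no atom: a cyclopentane (ring A: C1 quaternary with a methyl group, C2 with two methyl groups, C3 bearing bromine, then C4 and C5) and a cyclohexane (ring B: C1' tertiary carbinol, C2', C3', C4' bearing methyl and chlorine, C5' bearing bromine, C6'), joined only by the C1–C1' bond. It has five stereocentres, C1 (R) and C3 (S) in ring A and C1' (R), C4' (S) and C5' (S) in ring B; C1 and C1' are bonded to each other and both fully substituted, C4' and C5' are neighbours, and the C3 bromine is cis to ring B. In ring B, bromine and chlorine are trans to each other and both equatorial in the chair that keeps ring A equatorial, and the chlorine is cis to the C1' hydroxyl. The fragile groups are the tertiary alcohol next to a quaternary carbon (ionisation, 1,2-shifts), the tertiary chloride and the two secondary bromides, one of them neopentyl, so all three halogens must come after every strongly basic or reducing step. The real difficulty is that C1–C1' links two carbons without hydrogen, and that C1' is a stereocentre only because its arms C2' and C6' differ at the far side of ring B, so addition to a C1' carbonyl could not set it. The key step uses the fact that C1, C2 and C3 map onto the β-carbon, α-carbon and carbonyl carbon of 2,3-dimethylcyclopent-2-en-1-one, while C1'–C2' maps onto the enol ether double bond of a 1,4-cyclohexadiene whose other double bond is C4'=C5'. A (2+2) photocycloaddition forms C1–C1' together with a temporary C2–C2' bond; the cyclobutane ties the C2' arm to ring A, so the C1/C1' relationship becomes a matter of ring fusion. Its reductive opening leaves an enolate at C2 for the second methyl group, a carbonyl at C3 for the bromide and the C4'=C5' alkene for the bromine–chlorine pair.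

## Logic of the disconnections

**14 ⇒ 12 (through 13).** The C4'–Cl bond is cut and C4' is joined to the C1' oxygen, making ring B an oxygen-bridged bicycle. Direct addition to the C4'=C5' alkene would open the bromonium ion diaxially and should give the other diastereomer. In 12 the C5' bromine lies anti to the C4'–O bond and can hold the configuration while chloride replaces oxygen. The gain is that the tertiary chloride and the free tertiary alcohol appear together in the last step. The forward step must ionise C4'–O, with help from bromine, and not C1'–O, and must leave the C3 bromide alone.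

**12 ⇒ 10 (through 11).** The C3–Br bond is replaced by a C3–O bond of opposite configuration. The C3 stereocentre is thereby traced back to a reduction that a chiral reagent can control. The forward displacement must invert cleanly, without methyl migration from C2, without elimination and without interference from the C1' oxygen; this is why that oxygen is still tied up in the bridge at this stage.

**10 ⇒ 9.** The C3–H bond is cut, returning the carbonyl that the enone supplies. The forward reduction must place the hydroxyl trans to ring B under reagent control and spare the secondary bromide.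

**9 ⇒ 8.** The C5'–Br and C4'–O bonds are cut, giving back the C4'=C5' alkene and the free C1' hydroxyl. Two stereocentres disappear, and both are set from C1' alone, because only a bromonium ion anti to the hydroxyl can be captured across the ring. The forward step needs oxygen attack at the tertiary C4' and a ketone that is inert to the bromine source.

**8 ⇒ 6 (through 7).** One methyl group on C2 is removed and the C2–C2' bond is restored, closing the cyclobutane C1–C2–C2'–C1'. Reductive opening of a cyclobutyl ketone generates the enolate exactly at C2, and in 6 the relative configuration of C1 and C1' is locked by ring fusion. The demands are three: the ketyl must break C2–C2' and not the fusion bond C1–C2; the carbanion formed at C2' must not expel the oxygen on C1' (hence a free hydroxyl, which becomes an alkoxide); and methylation must occur on carbon.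

**6 ⇒ 5.** The O–H bond is exchanged for an O–Si bond. The enol oxygen must be capped for the two forward steps before this one and uncapped for the reductive opening. The desilylation must not open the strained cyclobutanol.

**5 ⇒ 3 + 4.** The C1–C1' and C2–C2' bonds are cut. This is the only disconnection in the plan that makes the congested C1–C1' bond, and it removes all four stereocentres at once, leaving two achiral partners. Tracing C1 and C1' through the sequence shows that 5, as written below, leads to C1 (R) and C1' (R) of 14, so the cis-anti-cis head-to-tail isomer is the one required. The enol oxygen carries a bulky silyl group and not an acetal, because an acetal would bind to and be cleaved by a strong Lewis acid. The forward step must be head-to-tail, cis-anti-cis, selective for the enol ether over C4'=C5', and selective for one face of 4.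

**3 ⇒ 2.** The ring C–H bonds at C3' and C6' are cut (re-aromatisation). Birch reduction of a para-disubstituted aryl ether gives only the 1,4-diene in which both substituted carbons stay sp2, which is the pattern C1'=C2', C4'=C5'. The silyl ether must survive dissolving-metal conditions and the work-up must not conjugate the diene.

**2 ⇒ 1.** The O–Si bond is cut; 1 is a bulk chemical and the silylation is routine.

## Other disconnections considered

**Alternative 1:** The cut is at C1'–C2' and C5'–C6', on both sides of the carbinol carbon, with boron standing in for the hydroxyl.
- Forward step: the alkenylboronic ester A1 (ring A complete) and the organolithium A2 form a boronate complex. A palladium catalyst with a chiral bisphosphine couples it with the alkenyl triflate A3: the butenyl group shifts from boron to C1' as the vinyl group bonds to C6', giving the tertiary boronic ester A4. Ring-closing metathesis and stereoretentive C–B oxidation would follow.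
- In favour: the C1' configuration is set by a ligand in a thermal reaction, a source of absolute control with broader precedent than the photochemical one; on this point it is the better plan. The C4'=C5' alkene is placed unambiguously by metathesis (equal to the chosen plan), and the oxygen arrives late, so it cannot be lost by β-elimination (better).
- Against: the C1–C1' bond is already present in A1, so the hardest bond is moved into an undefined synthesis of an enantiopure ring A carrying a quaternary carbon with an α-borylvinyl group. The metallate shift must create a fully substituted C1' next to that quaternary carbon, far more hindered than the cases this coupling is known for, and the ligand must override the neighbouring stereocentre.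
- Comparison: structurally, the chosen plan makes C1–C1' and fixes C1/C1' in one event from two achiral pieces. Mechanistically, a triplet diradical tolerates congestion better than a two-electron 1,2-shift. In step count, 9 steps compare with an estimated 15 or more.

**Alternative 2:** The cut is C2–C3 in ring A.
- Forward step: aldehyde A5 already carries, on C1, the methyl group, an isopropenyl group (the future C2), the chain C5–C4–C3 and ring B. An iron-based hydrogen-atom-transfer catalyst with a silane gives the tertiary C2 radical, which adds to the aldehyde carbon and closes ring A as the cyclopentanol A6.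
- In favour: a radical makes the hindered C2–C3 bond (equal to the chosen plan in logic). The C3 oxygen stereocentre is created in the ring-forming step, saving a separate reduction (better). The conditions are mild and need neither light nor dissolving metal (better).
- Against: C1–C1' and both adjacent stereocentres must already exist in A5, whose synthesis would need a stereocontrolled union of two fully substituted carbons, the very problem of this target. Radical addition to an aldehyde is reversible. The C3 configuration rests on substrate bias alone. In A6, ring B is a masked enone (acetal at C4', alkene at C5'=C6'), so methyl addition and a reductive 1,3-transposition of the alkene are still needed before any halogen chemistry.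
- Comparison: it solves ring A well but leaves the defining bond and configuration to earlier steps; the estimate is 15 to 18 steps.

**Alternative 3:** The cut is C1'–C6' and C2'–C3', a retro-Diels–Alder of ring B.
- Forward step: enal A7, a 2-substituted propenal whose substituent is the complete bromocyclopentane, is bound to a chiral cationic oxazaborolidine and reacts with the diene A8. This gives aldehyde A9 with C4'=C5', the methyl group at C4', and a formyl group on C1' in place of the hydroxyl.
- In favour: catalytic enantioselective Diels–Alder reactions of 2-substituted acroleins that create quaternary centres are well established, so the origin of the C1' configuration has better precedent than the chosen photochemical step (better). Ring B and its alkene form in one thermal step with unambiguous regiochemistry (equal). The C3 bromide is already present, so no late displacement is needed (better, if it survives).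
- Against: C1–C1' already exists in A7. Its α-substituent is a fully substituted carbon, so reactivity and the conformation assumed by the catalyst model are uncertain, and the catalyst must cooperate with the adjacent C1 centre. The formyl group must later be degraded to hydroxyl in the presence of a trisubstituted alkene, costing two or three steps.
- Comparison: it shares with the chosen plan the feature that the ring alkene distinguishes the two arms when C1' is set, but it forms bonds at the periphery of C1' and not the congested C1–C1' bond; the estimate is about 14 steps.

Key step: step 3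

Assumption: which antipode of the oxazaborolidine exposes the required face of 4 cannot be deduced safely for an α-methylated cyclopentenone, so the (S)-prolinol-derived catalyst is written and its mirror image is to be taken if the sense proves opposite; step 7 removes what is left of the wrong enantiomer in either case.

## Steps

Step 1
Reactants: 1 4-methylphenol
Product: 2 tert-butyldimethyl(4-methylphenoxy)silane
Conditions: TBSCl, imidazole, DMF, 23 °C
Reagents that add atoms: tert-butyldimethylsilyl chloride, CC(C)(C)[Si](C)(C)Cl
Why: Imidazole-promoted O-silylation of a phenol (silyl ether formation); this silyl group is taken because aryl silyl ethers of this kind are known to pass through dissolving-metal reduction and because it leaves no Lewis-basic acetal oxygen in the later enol ether.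

Step 2
Reactants: 2 tert-butyldimethyl(4-methylphenoxy)silane
Product: 3 tert-butyldimethyl[(4-methylcyclohexa-1,4-dien-1-yl)oxy]silane
Conditions: Li, NH3(l), THF, t-BuOH, −78 °C
Reagents that add atoms: none
Why: Birch reduction: the arene takes up two electrons and two protons so that the two donor-substituted carbons (C1' with oxygen, C4' with methyl) stay sp2, which gives the unconjugated 1,4-diene with the enol ether at C1'=C2' and the alkyl alkene at C4'=C5' as the only regioisomer. A cold, non-acidic work-up should keep the silyl enol ether intact and unconjugated.

Step 3
Reactants: 3 tert-butyldimethyl[(4-methylcyclohexa-1,4-dien-1-yl)oxy]silane; 4 2,3-dimethylcyclopent-2-en-1-one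
Product: 5 (1R,2S,7R,8R)-2-[(tert-butyldimethylsilyl)oxy]-1,5,8-trimethyltricyclo[6.3.0.0(2,7)]undec-4-en-9-one
Conditions: B-(2,4,6-trifluorophenyl)oxazaborolidine of (S)-α,α-bis(2,3-dimethylphenyl)prolinol (50 mol%), AlBr3 (50 mol%), CH2Cl2, hν (λ = 366 nm), −75 °C, 3 (5 equiv) added last
Reagents that add atoms: none
Why: Proposed new method: enantioselective intermolecular enone–alkene (2+2) photocycloaddition under an AlBr3-activated chiral oxazaborolidine is established for cyclohex-2-enones with simple alkenes, and the racemic photocycloaddition of cyclopentenones with enol ethers is classical, but the combination of a tetrasubstituted cyclopentenone, a silyl enol ether and the chiral Lewis acid has not been shown. The Lewis acid on the carbonyl oxygen of 4 moves the enone absorption to longer wavelength, so that at 366 nm the complex is excited in preference to free 4; after intersystem crossing the triplet enone adds to the electron-rich C1'=C2' bond of 3 to give a triplet 1,4-diradical, which closes the second bond after spin inversion. The one ring that forms, the cyclobutane C1–C2–C2'–C1', is therefore closed stepwise by radical recombination within a 1,4-diradical and not by a concerted process. C1 and C2 come out cis because a trans-fused bicyclo[3.2.0]heptanone is too strained, C1' and C2' are cis because they were the two ends of a ring double bond, ring B takes the anti position relative to ring A for steric reasons, and the face of 4 left open by the ligand fixes the absolute configuration of all four centres. The step needs head-to-tail orientation (oxygen-bearing C1' on the β-carbon C1), which the donor–acceptor polarity rule of enone photocycloadditions supplies, and attack on the enol ether and not on C4'=C5', which the higher electron density of the enol ether favours. The bulky, non-chelating silyl group, the low temperature and the late addition of 3 are meant to hold back dark Mukaiyama–Michael addition, isomerisation of the diene and hydrogen abstraction from its doubly allylic CH2 groups.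

Step 4
Reactants: 5 (1R,2S,7R,8R)-2-[(tert-butyldimethylsilyl)oxy]-1,5,8-trimethyltricyclo[6.3.0.0(2,7)]undec-4-en-9-one
Product: 6 (1R,2S,7R,8R)-2-hydroxy-1,5,8-trimethyltricyclo[6.3.0.0(2,7)]undec-4-en-9-one
Conditions: Bu4NF, AcOH, THF, 23 → 50 °C
Reagents that add atoms: none
Why: Fluoride-mediated desilylation of a tertiary silyl ether, buffered with acetic acid; the cyclobutanol should be stable because its hydroxyl is γ and not β to the ketone, so no retro-aldol opening is available (a head-to-head regioisomer would be a β-hydroxy ketone and would open, which helps to remove it). The hydroxyl is freed here on purpose: in step 5 the carbanion formed at C2' must sit next to an alkoxide, which cannot leave, and not next to a silyloxy group, which could be expelled.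

Step 5
Reactants: 6 (1R,2S,7R,8R)-2-hydroxy-1,5,8-trimethyltricyclo[6.3.0.0(2,7)]undec-4-en-9-one
Product: 8 (3R)-3-[(1R)-1-hydroxy-4-methylcyclohex-3-en-1-yl]-2,2,3-trimethylcyclopentan-1-one, via dilithium enolate-alkoxide 7 (not isolated)
Conditions: Li (2.2 equiv), NH3(l), THF, −78 °C; MeI, −78 → −33 °C; NH4Cl (aq)
Reagents that add atoms: iodomethane, CI
Why: Dissolving-metal reductive cleavage of a cyclobutyl ketone with alkylation of the enolate (reductive alkylation): the ketyl radical anion breaks the cyclobutane bond that lies parallel to the carbonyl π system, the exocyclic C2–C2' bond, which releases the ring strain and places the enolate at C2 only, while the C2' radical is reduced and protonated, the hydroxyl proton ending up on carbon so that no amide base is left over. Iodomethane should alkylate the enolate carbon far faster than the hindered lithium tertiary alkoxide, completing the geminal dimethyl group; C1 and C1' are untouched, and C2 is no longer a stereocentre.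

Step 6
Reactants: 8 (3R)-3-[(1R)-1-hydroxy-4-methylcyclohex-3-en-1-yl]-2,2,3-trimethylcyclopentan-1-one
Product: 9 (3R)-3-[(1R,3S,4S)-3-bromo-4-methyl-7-oxabicyclo[2.2.1]heptan-1-yl]-2,2,3-trimethylcyclopentan-1-one
Conditions: NBS, CH2Cl2, 0 °C
Reagents that add atoms: N-bromosuccinimide, O=C1CCC(=O)N1Br
Why: Bromoetherification (transannular haloetherification of a 4-substituted cyclohex-3-en-1-ol): only the bromonium ion on the face of C4'=C5' opposite to the C1' hydroxyl can be opened by that hydroxyl, which attacks the tertiary C4' and closes the oxygen bridge. This sets C4'–O cis to C1'–O by necessity and C5'–Br anti to the bridge, and it ties up the tertiary hydroxyl so that it cannot act as an internal nucleophile at C3 in step 8.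

Step 7
Reactants: 9 (3R)-3-[(1R,3S,4S)-3-bromo-4-methyl-7-oxabicyclo[2.2.1]heptan-1-yl]-2,2,3-trimethylcyclopentan-1-one
Product: 10 (1R,3R)-3-[(1R,3S,4S)-3-bromo-4-methyl-7-oxabicyclo[2.2.1]heptan-1-yl]-2,2,3-trimethylcyclopentan-1-ol
Conditions: (S)-1-methyl-3,3-diphenyltetrahydro-1H,3H-pyrrolo[1,2-c][1,3,2]oxazaborole (20 mol%), BH3·SMe2, THF, −20 °C; MeOH
Reagents that add atoms: none
Why: Corey–Bakshi–Shibata reduction: the oxazaborolidine–borane complex binds the carbonyl oxygen on the side of the smaller C4 methylene, away from the quaternary C2, and delivers hydride so as to give the (R)-carbinol, that is the C3 hydroxyl trans to ring B; this should also be the more open face, because the C1 methyl group is pseudo-axial on the other side. Since the sense is set by the reagent, any mirror-image ketone carried along is turned into the cis diastereomer, which is removed by chromatography, so the step should also raise the enantiomeric purity.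

Step 8
Reactants: 10 (1R,3R)-3-[(1R,3S,4S)-3-bromo-4-methyl-7-oxabicyclo[2.2.1]heptan-1-yl]-2,2,3-trimethylcyclopentan-1-ol
Product: 12 (1S,2S,4R)-2-bromo-4-[(1R,3S)-3-bromo-1,2,2-trimethylcyclopentyl]-1-methyl-7-oxabicyclo[2.2.1]heptane, via alkoxyphosphonium bromide 11 (not isolated)
Conditions: PPh3, CBr4, PhMe, 23 → 80 °C
Reagents that add atoms: tetrabromomethane, BrC(Br)(Br)Br
Why: Appel reaction: the alcohol becomes alkoxyphosphonium ion 11, which bromide displaces with inversion (SN2) from the face of C3 that is not screened by the pseudo-axial C1 methyl group, giving the C3 bromide cis to ring B. The centre is neopentyl, so heating is needed, but cyclopentyl carbons accept SN2 attack comparatively well, and the C1' oxygen, locked in the bicyclic ether, cannot reach C3.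

Step 9
Reactants: 12 (1S,2S,4R)-2-bromo-4-[(1R,3S)-3-bromo-1,2,2-trimethylcyclopentyl]-1-methyl-7-oxabicyclo[2.2.1]heptane
Product: 14 (1R,3S,4S)-3-bromo-1-[(1R,3S)-3-bromo-1,2,2-trimethylcyclopentyl]-4-chloro-4-methylcyclohexan-1-ol, via dichloroboryl ether 13 (not isolated)
Conditions: BCl3 (1.5 equiv), CH2Cl2, −78 → −20 °C; H2O
Reagents that add atoms: boron trichloride, ClB(Cl)Cl
Why: Lewis-acid cleavage of an ether with neighbouring-group participation: BCl3 binds the bridging oxygen, the C4'–O bond ionises with backside assistance from the antiperiplanar C5' bromine (bromonium ion), and chloride opens this ion at the tertiary C4' from the side the oxygen has left. Two inversions mean retention at C4', so chlorine ends up cis to the C1' oxygen and trans to bromine, the diequatorial pair that direct addition to the alkene would not give; hydrolysis of the B–O bond of 13 frees the tertiary alcohol.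

## Compound list

1 | 4-methylphenol | Cc1ccc(O)cc1 | starting material
2 | tert-butyldimethyl(4-methylphenoxy)silane | Cc1ccc(O[Si](C)(C)C(C)(C)C)cc1 | intermediate
3 | tert-butyldimethyl[(4-methylcyclohexa-1,4-dien-1-yl)oxy]silane | CC1=CCC(O[Si](C)(C)C(C)(C)C)=CC1 | intermediate
4 | 2,3-dimethylcyclopent-2-en-1-one | CC1=C(C)C(=O)CC1 | starting material
5 | (1R,2S,7R,8R)-2-[(tert-butyldimethylsilyl)oxy]-1,5,8-trimethyltricyclo[6.3.0.0(2,7)]undec-4-en-9-one (cis-anti-cis, head-to-tail; C1 = ring-A C1, C8 = ring-A C2, C2 = C1', C7 = C2') | O=C1CC[C@]2(C)[C@@]1(C)[C@H]1CC(C)=CC[C@]12O[Si](C)(C)C(C)(C)C | intermediate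
6 | (1R,2S,7R,8R)-2-hydroxy-1,5,8-trimethyltricyclo[6.3.0.0(2,7)]undec-4-en-9-one | O=C1CC[C@]2(C)[C@@]1(C)[C@H]1CC(C)=CC[C@]12O | intermediate
7 | dilithium (3R)-2,3-dimethyl-3-[(1R)-4-methyl-1-oxidocyclohex-3-en-1-yl]cyclopent-1-en-1-olate (formed in the flask, not isolated) | [Li]OC1=C(C)[C@@](C)(CC1)[C@@]1(O[Li])CCC(C)=CC1 | intermediate
8 | (3R)-3-[(1R)-1-hydroxy-4-methylcyclohex-3-en-1-yl]-2,2,3-trimethylcyclopentan-1-one | CC1(C)C(=O)CC[C@@]1(C)[C@@]1(O)CCC(C)=CC1 | intermediate
9 | (3R)-3-[(1R,3S,4S)-3-bromo-4-methyl-7-oxabicyclo[2.2.1]heptan-1-yl]-2,2,3-trimethylcyclopentan-1-one | CC1(C)C(=O)CC[C@@]1(C)[C@]12CC[C@](C)(O1)[C@@H](Br)C2 | intermediate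
10 | (1R,3R)-3-[(1R,3S,4S)-3-bromo-4-methyl-7-oxabicyclo[2.2.1]heptan-1-yl]-2,2,3-trimethylcyclopentan-1-ol | CC1(C)[C@H](O)CC[C@@]1(C)[C@]12CC[C@](C)(O1)[C@@H](Br)C2 | intermediate
11 | {[(1R,3R)-3-[(1R,3S,4S)-3-bromo-4-methyl-7-oxabicyclo[2.2.1]heptan-1-yl]-2,2,3-trimethylcyclopentyl]oxy}triphenylphosphonium bromide (formed in the flask, not isolated) | CC1(C)[C@H](O[P+](c2ccccc2)(c2ccccc2)c2ccccc2)CC[C@@]1(C)[C@]12CC[C@](C)(O1)[C@@H](Br)C2.[Br-] | intermediate
12 | (1S,2S,4R)-2-bromo-4-[(1R,3S)-3-bromo-1,2,2-trimethylcyclopentyl]-1-methyl-7-oxabicyclo[2.2.1]heptane | CC1(C)[C@@H](Br)CC[C@@]1(C)[C@]12CC[C@](C)(O1)[C@@H](Br)C2 | intermediate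
13 | dichloro{[(1R,3S,4S)-3-bromo-1-[(1R,3S)-3-bromo-1,2,2-trimethylcyclopentyl]-4-chloro-4-methylcyclohexyl]oxy}borane (formed in the flask, not isolated) | CC1(C)[C@@H](Br)CC[C@@]1(C)[C@@]1(OB(Cl)Cl)CC[C@](C)(Cl)[C@@H](Br)C1 | intermediate
14 | (1R,3S,4S)-3-bromo-1-[(1R,3S)-3-bromo-1,2,2-trimethylcyclopentyl]-4-chloro-4-methylcyclohexan-1-ol | CC1(C)[C@@H](Br)CC[C@@]1(C)[C@@]1(O)CC[C@](C)(Cl)[C@@H](Br)C1 | target

## Step count and least certain steps

Total: 9 steps. Longest linear sequence: 9 steps (1 to 14); 4 is bought and enters at step 3.

**Step 3 (key step, the one step beyond demonstrated scope).**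
- What may go wrong: the photochemical pathway is most likely to be lost to thermal Lewis-acid chemistry, namely conjugate addition of the silyl enol ether to the activated enone or acid-induced shift of the 1,4-diene into conjugation, because the catalyst is a very strong Lewis acid and 3 is nucleophilic and acid-sensitive. Next in line are low enantioselectivity (4 lacks the α-hydrogen that helps to fix the catalyst on simpler enones), hydrogen abstraction by the triplet from the doubly allylic CH2 groups of 3 with aromatisation, and leakage to head-to-head or cis-syn-cis addition.
- Fallback (known chemistry): set out from 3 and 4 and irradiate them directly (λ = 350 nm, CH2Cl2, −40 °C, no Lewis acid). This classical enone–enol ether photocycloaddition gives 5 as the racemate, that is together with the mirror-image photoadduct F1. Steps 4 to 6 are run unchanged on the racemate, so that 6, 7, 8 and 9 are accompanied by the mirror-image cyclobutanol F2, the mirror-image dilithium enolate-alkoxide F3 (not isolated), the mirror-image hydroxy ketone F4 and the mirror-image bromoether ketone F5. In step 7 the (S)-oxazaborolidine should reduce 9 to 10 and F5 mainly to the cis-alcohol F6, a diastereomer of 10 that is separated by chromatography. The route is rejoined at 10.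

**Step 8.**
- What may go wrong: ionisation of the alkoxyphosphonium ion may outrun backside attack, with migration of a C2 methyl group or elimination towards C4, because SN2 displacement at a secondary neopentyl carbon is slow.
- Fallback: set out from 9. Treat it with KN(SiMe3)2 and PhNTf2 (THF, −78 °C) to give the enol triflate F7. Miyaura borylation (B2pin2, PdCl2(dppf), KOAc, dioxane, 80 °C) gives the alkenylboronic ester F8. Hydrogenation with [Ir(cod)(PCy3)(py)]PF6 and H2 from the more open face of ring A should give the alkylboronic ester F9 with boron trans to ring B. Addition of 3,5-(CF3)2C6H3Li (THF, −78 °C) forms the lithium boronate complex F10 (not isolated), and NBS replaces boron by bromine with inversion at C3 (stereoinvertive halodeboronation of a secondary boronic ester). No cation is generated at C3. The route is rejoined at 12.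

**Step 9.**
- What may go wrong: cleavage on the wrong side of the oxygen bridge, at C1'–O, where ionisation relieves the crowding between the two fully substituted carbons and opens the way to skeletal shifts in ring A; or chloride attack at C5' of the bromonium ion with migration of bromine.
- Fallback: set out from 12 and open the bridge by acylative ether cleavage (AcCl, catalytic ZnCl2, CH2Cl2, 0 °C). Activation as an acyloxonium ion is much weaker, which should favour the bromine-assisted C4'–O cleavage over unassisted ionisation at C1'. This gives the tertiary acetate F11, which is deacetylated with i-Bu2AlH (CH2Cl2, −78 °C). The route is rejoined at 14.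

**Step 7.**
- What may go wrong: insufficient reagent control (slow catalysed reduction of a ketone flanked by a quaternary carbon, with uncatalysed borane reduction taking over), which would erode both the trans selectivity and the enantiomeric upgrading.
- Fallback: set out from 8 and reduce before the bridge is formed, with Me4NBH(OAc)3 (MeCN, AcOH, −20 °C). This reagent reduces the ketone only after exchange onto the C1' hydroxyl and therefore delivers hydride within the molecule to the ring-B face of C3, giving the trans-diol F12. Bromoetherification of F12 with NBS, as in step 6, rejoins the route at 10.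

## Further compounds

F1 | step 3 | (1S,2R,7S,8S)-2-[(tert-butyldimethylsilyl)oxy]-1,5,8-trimethyltricyclo[6.3.0.0(2,7)]undec-4-en-9-one (mirror image of 5) | O=C1CC[C@@]2(C)[C@]1(C)[C@@H]1CC(C)=CC[C@@]12O[Si](C)(C)C(C)(C)C
F2 | step 3 | (1S,2R,7S,8S)-2-hydroxy-1,5,8-trimethyltricyclo[6.3.0.0(2,7)]undec-4-en-9-one (mirror image of 6) | O=C1CC[C@@]2(C)[C@]1(C)[C@@H]1CC(C)=CC[C@@]12O
F3 | step 3 | dilithium (3S)-2,3-dimethyl-3-[(1S)-4-methyl-1-oxidocyclohex-3-en-1-yl]cyclopent-1-en-1-olate (mirror image of 7, not isolated) | [Li]OC1=C(C)[C@](C)(CC1)[C@]1(O[Li])CCC(C)=CC1
F4 | step 3 | (3S)-3-[(1S)-1-hydroxy-4-methylcyclohex-3-en-1-yl]-2,2,3-trimethylcyclopentan-1-one (mirror image of 8) | CC1(C)C(=O)CC[C@]1(C)[C@]1(O)CCC(C)=CC1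
F5 | step 3 | (3S)-3-[(1S,3R,4R)-3-bromo-4-methyl-7-oxabicyclo[2.2.1]heptan-1-yl]-2,2,3-trimethylcyclopentan-1-one (mirror image of 9) | CC1(C)C(=O)CC[C@]1(C)[C@@]12CC[C@@](C)(O1)[C@H](Br)C2
F6 | step 3 | (1R,3S)-3-[(1S,3R,4R)-3-bromo-4-methyl-7-oxabicyclo[2.2.1]heptan-1-yl]-2,2,3-trimethylcyclopentan-1-ol (cis-alcohol) | CC1(C)[C@H](O)CC[C@]1(C)[C@@]12CC[C@@](C)(O1)[C@H](Br)C2
F7 | step 8 | (4R)-4-[(1R,3S,4S)-3-bromo-4-methyl-7-oxabicyclo[2.2.1]heptan-1-yl]-4,5,5-trimethylcyclopent-1-en-1-yl trifluoromethanesulfonate | CC1(C)C(OS(=O)(=O)C(F)(F)F)=CC[C@@]1(C)[C@]12CC[C@](C)(O1)[C@@H](Br)C2
F8 | step 8 | 2-{(4R)-4-[(1R,3S,4S)-3-bromo-4-methyl-7-oxabicyclo[2.2.1]heptan-1-yl]-4,5,5-trimethylcyclopent-1-en-1-yl}-4,4,5,5-tetramethyl-1,3,2-dioxaborolane | CC1(C)C(B2OC(C)(C)C(C)(C)O2)=CC[C@@]1(C)[C@]12CC[C@](C)(O1)[C@@H](Br)C2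
F9 | step 8 | 2-{(1R,3R)-3-[(1R,3S,4S)-3-bromo-4-methyl-7-oxabicyclo[2.2.1]heptan-1-yl]-2,2,3-trimethylcyclopentyl}-4,4,5,5-tetramethyl-1,3,2-dioxaborolane | CC1(C)[C@H](B2OC(C)(C)C(C)(C)O2)CC[C@@]1(C)[C@]12CC[C@](C)(O1)[C@@H](Br)C2
F10 | step 8 | lithium boronate complex of F9 carrying 3,5-bis(trifluoromethyl)phenyl on boron (not isolated) | [Li+].CC1(C)[C@H]([B-]2(OC(C)(C)C(C)(C)O2)c2cc(cc(c2)C(F)(F)F)C(F)(F)F)CC[C@@]1(C)[C@]12CC[C@](C)(O1)[C@@H](Br)C2
F11 | step 9 | (1R,3S,4S)-3-bromo-1-[(1R,3S)-3-bromo-1,2,2-trimethylcyclopentyl]-4-chloro-4-methylcyclohexyl acetate | CC1(C)[C@@H](Br)CC[C@@]1(C)[C@@]1(OC(C)=O)CC[C@](C)(Cl)[C@@H](Br)C1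
F12 | step 7 | (1R,3R)-3-[(1R)-1-hydroxy-4-methylcyclohex-3-en-1-yl]-2,2,3-trimethylcyclopentan-1-ol | CC1(C)[C@H](O)CC[C@@]1(C)[C@@]1(O)CCC(C)=CC1
A1 | alternative 1 | 2-{1-[(1S,3R)-3-[(tert-butyldimethylsilyl)oxy]-1,2,2-trimethylcyclopentyl]ethenyl}-4,4,5,5-tetramethyl-1,3,2-dioxaborolane | CC1(C)[C@H](O[Si](C)(C)C(C)(C)C)CC[C@@]1(C)C(=C)B1OC(C)(C)C(C)(C)O1
A2 | alternative 1 | 3-methylbut-3-enyllithium | [Li]CCC(C)=C
A3 | alternative 1 | ethenyl trifluoromethanesulfonate | C=COS(=O)(=O)C(F)(F)F
A4 | alternative 1 | 2-{4-[3-[(tert-butyldimethylsilyl)oxy]-1,2,2-trimethylcyclopentyl]-7-methylocta-1,7-dien-4-yl}-4,4,5,5-tetramethyl-1,3,2-dioxaborolane (configuration as in the SMILES) | CC1(C)[C@H](O[Si](C)(C)C(C)(C)C)CC[C@@]1(C)[C@@](CC=C)(B1OC(C)(C)C(C)(C)O1)CCC(C)=C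
A5 | alternative 2 | 4-(8-hydroxy-1,4-dioxaspiro[4.5]dec-6-en-8-yl)-4,5-dimethylhex-5-enal (configuration as in the SMILES) | O=CCC[C@@](C(C)=C)(C)[C@@]1(O)CCC2(OCCO2)C=C1
A6 | alternative 2 | 8-(3-hydroxy-1,2,2-trimethylcyclopentyl)-1,4-dioxaspiro[4.5]dec-6-en-8-ol (configuration as in the SMILES) | CC1(C)[C@H](O)CC[C@@]1(C)[C@@]1(O)CCC2(OCCO2)C=C1
A7 | alternative 3 | 2-(3-bromo-1,2,2-trimethylcyclopentyl)prop-2-enal (configuration as in the SMILES) | CC1(C)[C@@H](Br)CC[C@@]1(C)C(=C)C=O
A8 | alternative 3 | 2-methylbuta-1,3-diene | C=CC(C)=C
A9 | alternative 3 | 1-(3-bromo-1,2,2-trimethylcyclopentyl)-4-methylcyclohex-3-ene-1-carbaldehyde (configuration as in the SMILES) | CC1(C)[C@@H](Br)CC[C@@]1(C)[C@@]1(C=O)CCC(C)=CC1
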